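How much target stands after 2.5 min at each of the five loadings, and does it keep climbing with catalyst? The hunch that more catalyst gives more target needs one number first.

the same everywhere: starting material 0.0010 M
- north-west: reagent 2 equiv; free catalyst 0.41 mol%; run made earlier
- north-east: reagent 2 equiv; free catalyst 3.4 mol%; run made earlier
- spring: reagent 2.00 equiv; free catalyst 0.8 mol%; time 2.5 min
- dusk: reagent 2.00 equiv; free catalyst 1.2 mol%; time 2.5 min
- winter: reagent 2.00 equiv; free catalyst 1.5 mol%; time 2.5 min
- autumn: reagent 2.00 equiv; free catalyst 2.5 mol%; time 2.5 min
- summer: reagent 2.00 equiv; free catalyst 4 mol%; time 2.5 min

| run | time / s | target / % | starting material / % |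
|---|---|---|---|
| north-west | 10.0 | 2 | 91 |
| north-west | 15.0 | 0 | 85 |
| north-west | 25.0 | 4 | 79 |
| north-west | 40.0 | 5 | 61 |
| north-west | 60.0 | 12 | 59 |
| north-west | 80.0 | 19 | 49 |
| north-east | 10.0 | 17 | 47 |
| north-east | 15.0 | 31 | 27 |
| north-east | 25.0 | 49 | 13 |
| north-east | 50.0 | 63 | 2 |
| north-east | 80.0 | 58 | 0 |

(each reading ± 2 percentage points)

- the analysis behind the earlier runs scatters by 2 percentage points, standard deviation
- "hardly changes" means that all values lie within two and a half points (for a concentration: within two and a half percent of the largest)

* amount of target at the end, in percent of the starting material charged for spring, dusk, winter, autumn, summer, in this order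
* how that number moves from the first to the last of them (rises, then falls / hardly changes / falls all the way / falls, then rises / rises all the way)

The fraction of starting material left is easier to work with than the target made. The north-east run reads 13% left at 25.0 s. Its readings fall like a pseudo-first-order decay, so each halving takes the same time. The halving time, in which the starting material left at a given loading falls to half, reads 8.49 s at 3.4 mol%. Scaled by the ratio of loadings, that predicts 70.4 s for the north-west run, whose own readings give 77.7 s. So each flask with this charge of starting material and reagent can be counted in halvings: its time over the halving time at its loading.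

On that count, north-east target reads 49% at 2.94 halvings. Its highest reading, 63%, comes at 5.89, and it reads 58% at 9.42. That slip of 5 percentage points is larger than the scatter of 2 points, but not by much.

The new flasks count 4.16, 6.23, 7.79, 13.0 and 20.8 halvings. Taking target to follow the same count, the reckoning here puts spring between 49% and 63%, dusk closer to the highest north-east reading than spring or winter, and winter between 63% and 58%. Autumn and summer lie beyond the last north-east reading, so they are expected lower, by an amount the runs do not give, and the row is expected to rise, then fall.

The forecast gives 65%, 68%, 63%, 42% and 22%, rises, then falls, on the ground: “Everything then depends on catalyst × time”.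

The flasks give 61.1%, 65.0%, 62.5%, 49.6% and 36.6%: rises, then falls.

    starting material + free catalyst → free catalyst + open intermediate (k = 2510 L mol⁻¹ s⁻¹)
    free catalyst + open intermediate ⇌ catalyst intermediate (K = 41000 L mol⁻¹, k = 2440 L mol⁻¹ s⁻¹)
    reagent + catalyst intermediate → free catalyst + target (k = 15600 L mol⁻¹ s⁻¹)
    reagent + free catalyst + target → free catalyst + over-reaction product (k = 3.20 × 10⁵ L² mol⁻² s⁻¹)

Dusk stands highest, with 28.0% of over-reaction product beside its target. Its 6.23 halvings leave 1.33% of the starting material, and dusk ends with 1.22%. Autumn at 1.25 min has run 6.49 halvings, which leave 1.11%; it holds 1.01% of starting material there, and 64.8% of target.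

All runs stem from a simulated flask from invented constants.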